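The data are calculated with constants of no real substance.

Elm is a closed, stirred vessel held at 100 °C, in which substrate and partner meet free catalyst and give target. It has been followed up to the time asked about.

| flask | substrate | partner | free catalyst | temperature | remark | time |
|---|---|---|---|---|---|---|
| elm | 0.80 M | 2.4 M | 16 mM | 100 °C | the very flask that is asked about, followed so far |  |
| cedar | 1.2 M | 2.4 M | 16 mM | 95 °C | run made earlier |  |
| flask | 0.80 M | 2.40 M | 16 mM | 100 °C |  | 5.0 h |

- elm (time / min: target / %, substrate / %): 25.0: 73, 22; 50.0: 61, 21; 80.0: 47, 21; 150: 37, 19; 300: 29, 24
- cedar (time / min: target / %, substrate / %): 1.00: 5, 96; 2.00: 11, 86; 3.00: 18, 82; 6.00: 30, 70; 12.0: 51, 48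

(standard deviation of a reading: 1.5 percentage points)

- north: at 5.0 h take out 90% of the target then present, then wait 2.5 h
- east: at 5.0 h add free catalyst, 100% of the amount charged, then wait 2.5 h
- west: change nothing and wait 2.5 h more
- north-east: at 5.0 h raise the temperature by 25 K, then wait 2.5 h

* target, in percent of the substrate first charged, at 5.0 h
* the remedy with the largest gain of target, or "none" below 2 percentage points (north / east / west / north-east / none)
* target present, with what was taken out counted in, in percent of the substrate first charged, after north
* target present, with what was taken out counted in, in percent of the substrate first charged, after west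

- target that was removed still counts
- additions bring no volume worth counting

The ledger is kept on substrate, the species in whose charge the readings are counted. In elm, [substrate] reads 22% at 25.0 min and 24% at 300 min, with a scatter of 1.5 percentage points, so that entry stopped moving early. Target stands at 29%, and the books do not close:

unseen entry = 47.0%

This entry was 5.00% at 25.0 min, and it grew while [target] fell from 73%, so target feeds it. Cedar, at 12.0 min, shows 1.00% unseen.

The fall of target slows, so this reckoning takes the exchange as settled and carries the ratio it leaves, 1.62, the split: unseen entry over target at the end of a run. Read as an equilibrium constant, it keeps target near 29% under west. Under north, the split is restored from what stays in the vessel: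

taken out = 26.1%

pool left = 49.9%

target regrown = 19.0%

total = 45.1%

The runs give no split at a second temperature, so north-east stays unreckoned here, and north is this reckoning's choice.

The forecast gave 28%, 42% after north and 27% after west, chose north, and held that “heating gives no clear gain”.

The flask gives 29.2% now, 45.4% after north and 29.0% after west. The best remedy is north-east, gaining 20 points against 16 points for north.

    partner + free catalyst → catalyst intermediate A (k = 11.0 M⁻¹ s⁻¹, Ea = 47.0 kJ mol⁻¹)
    substrate + catalyst intermediate A → catalyst intermediate B (k = 0.630 M⁻¹ s⁻¹, Ea = 53.0 kJ mol⁻¹)
    catalyst intermediate B ⇌ catalyst intermediate C (K = 1.00, k = 0.770 s⁻¹, Ea = 99.0 kJ mol⁻¹, ΔH = −33.0 kJ mol⁻¹)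
    catalyst intermediate C ⇌ free catalyst + target (K = 0.290 M, k = 0.280 s⁻¹, Ea = 93.0 kJ mol⁻¹, ΔH = 7.00 kJ mol⁻¹)
    2 catalyst intermediate A → spent catalyst (k = 0.670 M⁻¹ s⁻¹, Ea = 56.0 kJ mol⁻¹)
    2 partner → homo dimer (k = 0.00280 M⁻¹ s⁻¹, Ea = 95.0 kJ mol⁻¹)
    target + free catalyst ⇌ isomer of the product + free catalyst, rate k7*[free catalyst]*[target] forward; the back reaction follows from the equilibrium constant (K = 1.70, k = 0.0900 M⁻¹ s⁻¹, Ea = 55.0 kJ mol⁻¹, ΔH = −53.0 kJ mol⁻¹)
    (constants at 100 °C)

The unseen entry is isomer of the product, and north-east gains through it: with the path from target to isomer of the product struck out, its gain of 20 points becomes −0.029 points. With −53.0 kJ mol⁻¹ for that step, a rise of 25 K puts the split at 0.554. That reckoning sets target at 48.9% of the substrate charged, 20 points above now. The neighbour flask charged with 0.027 M free catalyst has target and isomer of the product together at 92.5% of its substrate charged, which the split would divide to leave 35.3% as target, but it holds 39.6%, with free catalyst at 4.63% of the catalyst charged.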